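**Plan**

1. Retrosynthesis: the butenolide C–O bond and C7–C8 are cut together (Ni/Cr coupling with lactonisation), which opens the ten-membered ring. The epoxide C12–O bond, the two esters and Me-20 are then taken back to a PMB ether, a silylene and an α-acetoxy aldehyde. Last, C1–C10 and C11–C12 of the cyclohexane are cut together.
2. Enabling feature: the six-membered ring (C1, C10, C11, C12, C13, C14) carries oxygen on C14 and on C11/C12. This is the pattern left by a 1-alkoxy-3-silyloxy diene C12=C13–C14=C1 and a 2-acyloxy enal C10=C11(–C20HO), so a [4+2] cycloaddition forms both bonds. C20 later becomes Me-20 and the acyloxy oxygen becomes the epoxide oxygen.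
3. Forward order: three fragments (C2–C7 aldehyde from nerol, C12–C15 alkoxy enone, C8–C11/C20 enal) → aldol (C1–C2) → cyclic silylene diene → cyclohexene by cycloaddition → C20 reduced to methyl, C2/C14 esters, epoxide → enol triflate → ten-membered ring and butenolide closed together.
4. Stereochemistry: C2 from a BINOL–titanium aldol. C1, C10, C11 and C12 from the cycloaddition (C2 relayed through the silylene ring, endo rule, alkene geometries). C14 from hydride attack on the open face. C12 is inverted in the epoxide closure. C7 from a chiral ligand on chromium. The Z C5=C6 alkene comes intact from nerol.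

Key step: step 12

Remark: locants are those of the target skeleton. C1 is the ring-fusion carbon with Me-15; C2 (butanoyloxy) to C9 are the other ten-ring carbons (C5 bears Me-16; C7 and C8 are shared with the lactone C17(Me-18)/C19); C10 is the ring-fusion CH; C11 (Me-20), C12, C13, C14 (acetoxy) complete the cyclohexane. β is the face of Me-15. TBDPS = t-BuPh2Si, PMB = 4-MeOC6H4CH2.

**Route**

Step 1
Reactants: 1 nerol
Product: 2 neryl TBDPS ether
Conditions: t-BuPh2SiCl, imidazole, DMF, rt
Reagents that add atoms: tert-butyl(chloro)diphenylsilane, CC(C)(C)[Si](Cl)(c1ccccc1)c1ccccc1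
Why: Standard silylation of a primary allylic alcohol; the Z alkene of nerol becomes C5=C6 of the target.

Step 2
Reactants: 2 neryl TBDPS ether
Product: 4 (4Z)-6-{[tert-butyl(diphenyl)silyl]oxy}-4-methylhex-4-enal, via secondary ozonide 3 (not isolated)
Conditions: O3 (1 equiv, Sudan red end point), CH2Cl2, pyridine, −78 °C; then PPh3
Reagents that add atoms: ozone, [O-][O+]=O
Why: Ozonolysis with reductive work-up should cleave the remote, more electron-rich isopropylidene alkene in preference to the alkene deactivated by the allylic silyloxy group.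

Step 3
Reactants: 5 pent-1-yn-3-ol
Product: 6 pent-1-yn-3-one
Conditions: MnO2, CH2Cl2, rt
Reagents that add atoms: none
Why: Oxidation of a propargylic alcohol to the ynone with activated MnO2.

Step 4
Reactants: 6 pent-1-yn-3-one
Product: 7 (1E)-1-[(4-methoxybenzyl)oxy]pent-1-en-3-one
Conditions: 4-MeOC6H4CH2OH, DABCO (cat.), CH2Cl2, rt
Reagents that add atoms: 4-methoxybenzyl alcohol, COc1ccc(CO)cc1
Why: Amine-catalysed oxa-Michael addition of an alcohol to a terminal ynone, which should give the thermodynamically preferred E β-alkoxy enone.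

Step 5
Reactants: 7 (1E)-1-[(4-methoxybenzyl)oxy]pent-1-en-3-one
Product: 8 {[(1E,3Z)-1-[(4-methoxybenzyl)oxy]penta-1,3-dien-3-yl]oxy}(trimethyl)silane
Conditions: Me3SiOTf, Et3N, Et2O, 0 °C
Reagents that add atoms: trimethylsilyl trifluoromethanesulfonate, C[Si](C)(C)OS(=O)(=O)C(F)(F)F
Why: Soft enolisation and O-silylation on the only enolisable (ethyl) side of the vinylogous ester gives the 1-alkoxy-3-silyloxy diene.

Step 6
Reactants: 8 silyl dienol ether and 4 aldehyde
Product: 10 (1E,5S,8Z)-10-{[tert-butyl(diphenyl)silyl]oxy}-5-hydroxy-1-[(4-methoxybenzyl)oxy]-4,8-dimethyldeca-1,8-dien-3-one (both C4 epimers), via O-trimethylsilyl aldol 9 (not isolated)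
Conditions: (R)-BINOL (20 mol%), Ti(OiPr)4 (10 mol%), 4 Å MS, Et2O, −20 °C; then Bu4NF, AcOH, THF, 0 °C
Reagents that add atoms: none
Why: Enantioselective Mukaiyama aldol addition of a 1-alkoxy-3-silyloxy diene to an aldehyde under BINOL–titanium catalysis; by analogy with other additions of this catalyst the (R)-ligand should direct attack to the Re face of the aldehyde (2S; the (S)-ligand is used if the sense proves opposite), the mixture at the methyl-bearing carbon is irrelevant because that centre becomes trigonal in step 7, and buffered fluoride removes the silyl group without acid-induced cyclisation to a dihydropyranone.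

Step 7
Reactants: 10 aldol adduct
Product: 11 (4S)-2,2-di-tert-butyl-4-[(3Z)-5-{[tert-butyl(diphenyl)silyl]oxy}-3-methylpent-3-en-1-yl]-6-{(E)-2-[(4-methoxybenzyl)oxy]ethenyl}-5-methyl-4H-1,3,2-dioxasiline
Conditions: t-Bu2Si(OTf)2, Et3N, CH2Cl2, −78 to 0 °C
Reagents that add atoms: di-tert-butylsilanediyl bis(trifluoromethanesulfonate), CC(C)(C)[Si](OS(=O)(=O)C(F)(F)F)(OS(=O)(=O)C(F)(F)F)C(C)(C)C
Why: O-Silylation of the alcohol followed by intramolecular silyl enol ether formation (silyl triflate/amine) toward the only α-CH closes the six-membered silylene ring, which fixes the enol ether geometry (Me-15 cis to the vinyl group) and places the C2 stereocentre next to the diene terminus.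

Step 8
Reactants: 12 3-bromopropan-1-ol
Product: 13 (3-bromopropoxy)(tert-butyl)diphenylsilane
Conditions: t-BuPh2SiCl, imidazole, DMF, rt
Reagents that add atoms: tert-butyl(chloro)diphenylsilane, CC(C)(C)[Si](Cl)(c1ccccc1)c1ccccc1
Why: Standard silylation of a primary alcohol.

Step 9
Reactants: 13 bromide and 14 methyl 2,2-dimethoxyacetate
Product: 16 5-{[tert-butyl(diphenyl)silyl]oxy}-1,1-dimethoxypentan-2-one, via Grignard reagent 15 (not isolated)
Conditions: Mg, THF, rt; then 14, THF, −78 °C; aq NH4Cl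
Reagents that add atoms: none
Why: Grignard acylation by an α,α-dialkoxy ester should stop at the ketone at low temperature because the chelated tetrahedral intermediate survives until work-up.

Step 10
Reactants: 16 α-keto acetal
Product: 18 (2Z)-5-{[tert-butyl(diphenyl)silyl]oxy}-1,1-dimethoxypent-2-en-2-yl acetate, via potassium enolate 17 (not isolated)
Conditions: KN(SiMe3)2, THF, −78 °C; then Ac2O
Reagents that add atoms: acetic anhydride, CC(=O)OC(C)=O
Why: Kinetic deprotonation at the less hindered CH2 should give the enolate with the alkyl chain cis to O–, and O-acetylation fixes the acetoxy group cis to C9.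

Step 11
Reactants: 18 enol acetate acetal
Product: 19 (2Z)-5-{[tert-butyl(diphenyl)silyl]oxy}-1-oxopent-2-en-2-yl acetate
Conditions: TsOH·H2O (cat.), acetone/H2O, rt
Reagents that add atoms: water, O
Why: Hydrolysis of an allylic-type dimethyl acetal, which is much faster than cleavage of the enol acetate or the silyl ether, frees the 2-acetoxy enal without change of alkene geometry.

Step 12
Reactants: 11 silylene diene and 19 2-acetoxy enal
Product: 20 cycloadduct (ring cyclohexene with 1β-Me/10β-CH2CH2OTBDPS/11β-OAc/11α-CHO/12α-OPMB and the C13=C14 enol ether tied to O2 by t-Bu2Si)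
Conditions: PhMe (1 M), BHT (cat.), 90 °C, sealed tube; Et3N-deactivated SiO2
Reagents that add atoms: none
Why: A thermal, concerted but asynchronous normal-demand [4+2] cycloaddition joins the HOMO of the 1-alkoxy-3-silyloxy diene C12=C13–C14=C1 of 11 to the LUMO of the captodative enal C10=C11 of 19, the most nucleophilic diene terminus C1 bonding to the enal β-carbon C10 and C12 to the formyl-bearing C11. The closest known reaction type is the Diels–Alder reaction of 1-alkoxy-3-silyloxy dienes with 2-substituted acroleins, 2-acyloxyacroleins included. The cyclohexene ring (C1, C10, C11, C12, C13, C14) is closed by suprafacial–suprafacial union of the 4π and 2π components, both σ bonds forming in one transition state. C1 is set by the C2 stereocentre, whose side chain sits pseudoaxial on the silylene ring (allylic strain with Me-15) so that C10 bonds to the opposite face; C10 and C11 are set by suprafacial transfer of the Z geometry of 19 (C9 cis to OAc) together with the endo orientation of the formyl group; C12 is set by the E geometry of the alkoxyvinyl group, which with the endo rule puts the PMB ether cis to formyl and trans to the acetoxy oxygen. The step needs regio-, endo- and π-facial selectivity: the first follows from the matched polarisation of the partners, the second from secondary overlap of the formyl group (no Lewis acid is used, so the aldehyde C=O should not compete as a heterodienophile), the third from the silylene ring, which also locks Me-15 inside and C2 outside on the diene terminus. The adduct should thus carry O11 (β) and O12 (α) trans to each other, ready for the later epoxide closure, and C2 trans to C9 across the new C1–C10 bond as the trans ring fusion requires.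

Step 13
Reactants: 20 cycloadduct
Product: 21 C20 primary alcohol/11β-tertiary alcohol (1,2-diol)
Conditions: LiAlH4, Et2O, −20 to 0 °C
Reagents that add atoms: none
Why: Hydride reduction of the aldehyde and reductive removal of the tertiary acetate give the 1,2-diol, while the silyl enol ether, silyl ethers and PMB ether are inert.

Step 14
Reactants: 21 diol
Product: 24 11β-hydroxy-11α-methyl compound (C20 is now Me-20), via C20 tosylate 22 (not isolated), via spiro-epoxide 23 (not isolated)
Conditions: NaH, 1-(p-tolylsulfonyl)imidazole, THF, 0 °C to rt; then LiBHEt3, 0 °C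
Reagents that add atoms: none
Why: Selective sulfonylation of the primary alkoxide and closure by the tertiary alkoxide give the terminal spiro-epoxide, which hydride opens by SN2 attack at the CH2 terminus, so the C11–O bond and its β configuration are untouched.

Step 15
Reactants: 24 silylene enol ether
Product: 25 C14 ketone with free 2-OH and 11β-OH
Conditions: HF·pyridine, pyridine, THF, 0 °C
Reagents that add atoms: none
Why: Cyclic di-tert-butylsilylenes are cleaved by buffered HF much faster than primary TBDPS ethers, which unmasks the ketone and the C2 alcohol under conditions too mild to eliminate the β-alkoxy group.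

Step 16
Reactants: 25 β-hydroxy ketone
Product: 26 2-O-butanoyl C14 ketone
Conditions: (n-PrCO)2O, Et3N, DMAP, CH2Cl2, 0 °C to rt
Reagents that add atoms: butanoic anhydride, CCCC(=O)OC(=O)CCC
Why: DMAP-catalysed acylation of the only secondary alcohol; the hindered tertiary C11–OH should not react and the quaternary C1 rules out β-elimination.

Step 17
Reactants: 26 ketone
Product: 27 2-O-butanoyl 14α-alcohol
Conditions: LiBH(s-Bu)3, THF, −78 °C; AcOH quench at −78 °C
Reagents that add atoms: none
Why: The bulky hydride should attack along the equatorial trajectory from the β face because axial approach is blocked by the syn-axial 12α-OPMB group, giving the axial 14α-alcohol (anti to O2); the cold acidic quench limits 1,3-acyl shift from O2.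

Step 18
Reactants: 27 alcohol
Product: 28 2-O-butanoyl 14α-acetate
Conditions: Ac2O, pyridine, DMAP, CH2Cl2, rt
Reagents that add atoms: acetic anhydride, CC(=O)OC(C)=O
Why: Acetylation of the secondary alcohol; the tertiary C11–OH is left free.

Step 19
Reactants: 28 PMB ether
Product: 29 11β,12α-diol
Conditions: DDQ, CH2Cl2/pH 7 buffer, 0 °C
Reagents that add atoms: none
Why: Oxidative cleavage of the PMB ether; silyl ethers, esters and the trisubstituted alkene should survive.

Step 20
Reactants: 29 diol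
Product: 31 11β,12β-epoxide (bis-TBDPS ether), via 12α-mesylate 30 (not isolated)
Conditions: MsCl, Et3N, CH2Cl2, 0 °C; then DBU, rt
Reagents that add atoms: none
Why: Sulfonylation of the secondary 12α-alcohol and intramolecular Williamson closure by the trans-diaxial 11β-alkoxide invert C12 and give the β-epoxide; immediate mesylation forestalls acetyl shift from O14.

Step 21
Reactants: 31 bis-silyl ether
Product: 32 epoxy diol (C7–OH and C8–OH free)
Conditions: Bu4NF, AcOH, THF, rt
Reagents that add atoms: none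
Why: Buffered fluoride removes both primary TBDPS groups; opening of the epoxide by the C8 alcohol would need a trans-diaxial bridge and is not expected.

Step 22
Reactants: 32 diol
Product: 33 epoxy dialdehyde (C7 Z-enal and C8 aldehyde)
Conditions: Dess–Martin periodinane, NaHCO3, CH2Cl2, 0 °C to rt
Reagents that add atoms: none
Why: Buffered Dess–Martin oxidation of both primary alcohols under neutral conditions that should leave the Z enal geometry and the epoxide intact.

Step 23
Reactants: 34 ethyl 2-methyl-3-oxobutanoate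
Product: 35 ethyl 2-diazopropanoate
Conditions: 4-AcNHC6H4SO2N3, DBU, MeCN, 0 °C to rt
Reagents that add atoms: 4-acetamidobenzenesulfonyl azide, CC(=O)Nc1ccc(cc1)S(=O)(=O)N=[N+]=[N-]
Why: Deacylative Regitz diazo transfer to a 2-substituted acetoacetate.

Step 24
Reactants: 33 dialdehyde and 35 ethyl 2-diazopropanoate
Product: 36 C8 β-keto ester (C17 epimers)
Conditions: SnCl2 (10 mol%), CH2Cl2, rt
Reagents that add atoms: none
Why: Roskamp homologation (addition of the diazo ester to the aldehyde, then 1,2-hydride shift with loss of N2) should take place at the saturated C8 aldehyde, because conjugated enals are poor substrates and SnCl2 is a weak Lewis acid toward the hindered epoxide.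

Step 25
Reactants: 36 β-keto ester
Product: 37 (Z)-enol triflate (C8–OTf cis to CO2Et)
Conditions: Tf2O, Et3N, LiOTf, CH2Cl2, −78 to 0 °C
Reagents that add atoms: trifluoromethanesulfonic anhydride, O=S(=O)(OS(=O)(=O)C(F)(F)F)C(F)(F)F
Why: O-Sulfonylation of the lithium-chelated enolate, in which lithium bridges the ketone and ester oxygens, should give the Z enol triflate.

Step 26
Reactants: 37 enol triflate
Product: 39 target (2-butanoyloxy-14-acetoxy-11β,12β-epoxy butenolide), via macrocyclic hydroxy ester 38 (not isolated)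
Conditions: CrCl2 (4 equiv), NiCl2 (cat.), chiral 2-(oxazolin-2-yl)-N-mesylanilide ligand, Et3N, THF/MeCN, rt, 1 mM; then SiO2
Reagents that add atoms: none
Why: Nozaki–Hiyama–Kishi reaction: zerovalent nickel inserts into the C8–OTf bond, transmetallation gives the alkenyl trivalent chromium species, which adds to the C7 aldehyde and closes the ten-membered ring; the ligand antipode that directs Si-face addition sets 7R, and the alkoxide then lactonises onto the cis ethyl ester to give the butenolide.

**Compound list**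

1 | nerol, (2Z)-3,7-dimethylocta-2,6-dien-1-ol | CC(C)=CCC/C(C)=C\CO | starting material
2 | neryl tert-butyldiphenylsilyl ether | CC(C)=CCC/C(C)=C\CO[Si](c1ccccc1)(c1ccccc1)C(C)(C)C | intermediate
3 | secondary ozonide of the isopropylidene alkene of 2 | CC1(C)OOC(CC/C(C)=C\CO[Si](c2ccccc2)(c2ccccc2)C(C)(C)C)O1 | intermediate
4 | (4Z)-6-{[tert-butyl(diphenyl)silyl]oxy}-4-methylhex-4-enal | O=CCC/C(C)=C\CO[Si](c1ccccc1)(c1ccccc1)C(C)(C)C | intermediate
5 | pent-1-yn-3-ol | CCC(O)C#C | starting material
6 | pent-1-yn-3-one | CCC(=O)C#C | intermediate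
7 | (1E)-1-[(4-methoxybenzyl)oxy]pent-1-en-3-one | CCC(=O)/C=C/OCc1ccc(OC)cc1 | intermediate
8 | {[(1E,3Z)-1-[(4-methoxybenzyl)oxy]penta-1,3-dien-3-yl]oxy}(trimethyl)silane | C/C=C(/C=C/OCc1ccc(OC)cc1)O[Si](C)(C)C | intermediate
9 | O-trimethylsilyl ether of 10 | COc1ccc(CO/C=C/C(=O)C(C)[C@@H](O[Si](C)(C)C)CC/C(C)=C\CO[Si](c2ccccc2)(c2ccccc2)C(C)(C)C)cc1 | intermediate
10 | (1E,5S,8Z)-10-{[tert-butyl(diphenyl)silyl]oxy}-5-hydroxy-1-[(4-methoxybenzyl)oxy]-4,8-dimethyldeca-1,8-dien-3-one (both C4 epimers) | COc1ccc(CO/C=C/C(=O)C(C)[C@@H](O)CC/C(C)=C\CO[Si](c2ccccc2)(c2ccccc2)C(C)(C)C)cc1 | intermediate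
11 | (4S)-2,2-di-tert-butyl-4-[(3Z)-5-{[tert-butyl(diphenyl)silyl]oxy}-3-methylpent-3-en-1-yl]-6-{(E)-2-[(4-methoxybenzyl)oxy]ethenyl}-5-methyl-4H-1,3,2-dioxasiline | COc1ccc(CO/C=C/C2=C(C)[C@H](CC/C(C)=C\CO[Si](c3ccccc3)(c3ccccc3)C(C)(C)C)O[Si](C(C)(C)C)(C(C)(C)C)O2)cc1 | intermediate
12 | 3-bromopropan-1-ol | OCCCBr | starting material
13 | (3-bromopropoxy)(tert-butyl)diphenylsilane | BrCCCO[Si](c1ccccc1)(c1ccccc1)C(C)(C)C | intermediate
14 | methyl 2,2-dimethoxyacetate | COC(OC)C(=O)OC | starting material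
15 | (3-{[tert-butyl(diphenyl)silyl]oxy}propyl)magnesium bromide | Br[Mg]CCCO[Si](c1ccccc1)(c1ccccc1)C(C)(C)C | intermediate
16 | 5-{[tert-butyl(diphenyl)silyl]oxy}-1,1-dimethoxypentan-2-one | COC(OC)C(=O)CCCO[Si](c1ccccc1)(c1ccccc1)C(C)(C)C | intermediate
17 | potassium (Z)-enolate of 16 | [K+].[O-]/C(=C\CCO[Si](c1ccccc1)(c1ccccc1)C(C)(C)C)C(OC)OC | intermediate
18 | (2Z)-5-{[tert-butyl(diphenyl)silyl]oxy}-1,1-dimethoxypent-2-en-2-yl acetate | CC(=O)O/C(=C\CCO[Si](c1ccccc1)(c1ccccc1)C(C)(C)C)C(OC)OC | intermediate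
19 | (2Z)-5-{[tert-butyl(diphenyl)silyl]oxy}-1-oxopent-2-en-2-yl acetate | CC(=O)O/C(C=O)=C\CCO[Si](c1ccccc1)(c1ccccc1)C(C)(C)C | intermediate
20 | cycloadduct: 1β-Me, 10β-CH2CH2OTBDPS, 11β-OAc, 11α-CHO, 12α-OPMB, C13=C14 enol ether bridged to O2 by t-Bu2Si, 2S side chain | CC(C)(C)[Si]1(C(C)(C)C)O[C@@H](CC/C(C)=C\CO[Si](c2ccccc2)(c2ccccc2)C(C)(C)C)[C@]2(C)[C@@H](CCO[Si](c3ccccc3)(c3ccccc3)C(C)(C)C)[C@@](C=O)(OC(C)=O)[C@H](OCc3ccc(OC)cc3)C=C2O1 | intermediate
21 | 1,2-diol of 20 (C20 CH2OH, 11β-OH) | CC(C)(C)[Si]1(C(C)(C)C)O[C@@H](CC/C(C)=C\CO[Si](c2ccccc2)(c2ccccc2)C(C)(C)C)[C@]2(C)[C@@H](CCO[Si](c3ccccc3)(c3ccccc3)C(C)(C)C)[C@@](CO)(O)[C@H](OCc3ccc(OC)cc3)C=C2O1 | intermediate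
22 | C20 p-toluenesulfonate of 21 | CC(C)(C)[Si]1(C(C)(C)C)O[C@@H](CC/C(C)=C\CO[Si](c2ccccc2)(c2ccccc2)C(C)(C)C)[C@]2(C)[C@@H](CCO[Si](c3ccccc3)(c3ccccc3)C(C)(C)C)[C@@](COS(=O)(=O)c3ccc(C)cc3)(O)[C@H](OCc3ccc(OC)cc3)C=C2O1 | intermediate
23 | C11/C20 spiro-epoxide | CC(C)(C)[Si]1(C(C)(C)C)O[C@@H](CC/C(C)=C\CO[Si](c2ccccc2)(c2ccccc2)C(C)(C)C)[C@]2(C)[C@@H](CCO[Si](c3ccccc3)(c3ccccc3)C(C)(C)C)[C@]3(CO3)[C@H](OCc3ccc(OC)cc3)C=C2O1 | intermediate
24 | 11β-hydroxy-11α-methyl silylene enol ether | CC(C)(C)[Si]1(C(C)(C)C)O[C@@H](CC/C(C)=C\CO[Si](c2ccccc2)(c2ccccc2)C(C)(C)C)[C@]2(C)[C@@H](CCO[Si](c3ccccc3)(c3ccccc3)C(C)(C)C)[C@@](C)(O)[C@H](OCc3ccc(OC)cc3)C=C2O1 | intermediate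
25 | C14 ketone with 2-OH, 11β-OH and 12α-OPMB | O[C@@H](CC/C(C)=C\CO[Si](c1ccccc1)(c1ccccc1)C(C)(C)C)[C@]1(C)[C@@H](CCO[Si](c2ccccc2)(c2ccccc2)C(C)(C)C)[C@@](C)(O)[C@H](OCc2ccc(OC)cc2)CC1=O | intermediate
26 | 2-O-butanoyl C14 ketone | CCCC(=O)O[C@@H](CC/C(C)=C\CO[Si](c1ccccc1)(c1ccccc1)C(C)(C)C)[C@]1(C)[C@@H](CCO[Si](c2ccccc2)(c2ccccc2)C(C)(C)C)[C@@](C)(O)[C@H](OCc2ccc(OC)cc2)CC1=O | intermediate
27 | 2-O-butanoyl 14α-alcohol | CCCC(=O)O[C@@H](CC/C(C)=C\CO[Si](c1ccccc1)(c1ccccc1)C(C)(C)C)[C@]1(C)[C@@H](CCO[Si](c2ccccc2)(c2ccccc2)C(C)(C)C)[C@@](C)(O)[C@H](OCc2ccc(OC)cc2)C[C@@H]1O | intermediate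
28 | 2-O-butanoyl 14α-acetate (12α-OPMB, 11β-OH) | CCCC(=O)O[C@@H](CC/C(C)=C\CO[Si](c1ccccc1)(c1ccccc1)C(C)(C)C)[C@]1(C)[C@@H](CCO[Si](c2ccccc2)(c2ccccc2)C(C)(C)C)[C@@](C)(O)[C@H](OCc2ccc(OC)cc2)C[C@@H]1OC(C)=O | intermediate
29 | 11β,12α-diol | CCCC(=O)O[C@@H](CC/C(C)=C\CO[Si](c1ccccc1)(c1ccccc1)C(C)(C)C)[C@]1(C)[C@@H](CCO[Si](c2ccccc2)(c2ccccc2)C(C)(C)C)[C@@](C)(O)[C@H](O)C[C@@H]1OC(C)=O | intermediate
30 | 12α-methanesulfonate of 29 | CCCC(=O)O[C@@H](CC/C(C)=C\CO[Si](c1ccccc1)(c1ccccc1)C(C)(C)C)[C@]1(C)[C@@H](CCO[Si](c2ccccc2)(c2ccccc2)C(C)(C)C)[C@@](C)(O)[C@H](OS(C)(=O)=O)C[C@@H]1OC(C)=O | intermediate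
31 | 11β,12β-epoxide, bis-TBDPS ether | CCCC(=O)O[C@@H](CC/C(C)=C\CO[Si](c1ccccc1)(c1ccccc1)C(C)(C)C)[C@]1(C)[C@@H](CCO[Si](c2ccccc2)(c2ccccc2)C(C)(C)C)[C@@]2(C)O[C@H]2C[C@@H]1OC(C)=O | intermediate
32 | epoxy diol (C7–OH, C8–OH) | CCCC(=O)O[C@@H](CC/C(C)=C\CO)[C@]1(C)[C@@H](CCO)[C@@]2(C)O[C@H]2C[C@@H]1OC(C)=O | intermediate
33 | epoxy dialdehyde (C7 Z-enal, C8 aldehyde) | CCCC(=O)O[C@@H](CC/C(C)=C\C=O)[C@]1(C)[C@@H](CC=O)[C@@]2(C)O[C@H]2C[C@@H]1OC(C)=O | intermediate
34 | ethyl 2-methyl-3-oxobutanoate | CCOC(=O)C(C)C(C)=O | starting material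
35 | ethyl 2-diazopropanoate | CCOC(=O)C(C)=[N+]=[N-] | intermediate
36 | C8 β-keto ester (C17 epimers) | CCCC(=O)O[C@@H](CC/C(C)=C\C=O)[C@]1(C)[C@@H](CC(=O)C(C)C(=O)OCC)[C@@]2(C)O[C@H]2C[C@@H]1OC(C)=O | intermediate
37 | (Z)-enol triflate | CCCC(=O)O[C@@H](CC/C(C)=C\C=O)[C@]1(C)[C@@H](C/C(OS(=O)(=O)C(F)(F)F)=C(\C)C(=O)OCC)[C@@]2(C)O[C@H]2C[C@@H]1OC(C)=O | intermediate
38 | macrocyclic (7R)-hydroxy ethyl ester | CCCC(=O)O[C@H]1CC/C(C)=C\[C@@H](O)/C(=C(/C)C(=O)OCC)C[C@H]2[C@@]3(C)O[C@H]3C[C@H](OC(C)=O)[C@]12C | intermediate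
39 | target CNP0220791.2 | CCCC(=O)O[C@H]1CC/C(C)=C\[C@H]2OC(=O)C(C)=C2C[C@H]2[C@@]3(C)O[C@H]3C[C@H](OC(C)=O)[C@]12C | target

**Step count**

Total step count: 26. Longest linear sequence: 19 steps (3, 4, 5, 6, 7, 12–22, 24–26).

**Steps most likely to fail, with fallbacks**

Step 12. What may go wrong: slow cycloaddition at the fully substituted diene terminus, or loss of endo or π-facial selectivity, giving C10/C11 diastereomers. The fallback replaces the thermal cycloaddition with a chelate-controlled, stepwise Mukaiyama–Michael/ring-closure sequence at low temperature, using a two-point-binding ester in place of the formyl dienophile. It sets out from 13 and 11. The Grignard reagent 15 is acylated with dimethyl oxalate at −78 °C to give methyl 5-{[tert-butyl(diphenyl)silyl]oxy}-2-oxopentanoate F1. Enol acetylation (Ac2O, Et3N, DMAP) gives methyl (2Z)-2-acetoxy-5-{[tert-butyl(diphenyl)silyl]oxy}pent-2-enoate F2. F2 and 11 are combined with a chelating Lewis acid (MgBr2·OEt2 or Me2AlCl, CH2Cl2, −78 to −40 °C) to give the ester analogue of the cycloadduct F3, which has CO2Me in place of CHO on C11. LiAlH4 reduces the ester and the acetate of F3, and the route is rejoined at 21.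

Step 26. What may go wrong: oligomerisation in competition with ten-ring closure, poor facial selectivity at C7, or Z to E drift of the enal. The fallback sets C7 by protonation instead of by the C–C bond formation. It sets out from 37. The ring is closed without the chiral ligand (CrCl2, NiCl2, DMF, high dilution), accepting 39 together with the C7 epimer of the target F4. F4 (or the mixture) is converted with i-Pr3SiOTf/Et3N at −78 °C into the 2-(triisopropylsilyloxy)furan F5, in which C7 is trigonal. F5 is desilylated with Bu4NF/AcOH at low temperature, the proton reaching C7 from the exposed outer face of the macrocycle. If kinetic protonation favours F4, equilibration with DBU gives the thermodynamic epimer ratio instead. The fallback returns at 39.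

Step 17. What may go wrong: insufficient facial selectivity in the hydride addition, or butanoyl migration from O2 to O14. The fallback sets C14 by intramolecular hydride delivery before any ester is present. It sets out from 25. An Evans–Saksena reduction with Me4NBH(OAc)3 (MeCN/AcOH, −20 °C), in which the C2 hydroxyl binds boron and delivers hydride, should give the 1,3-anti diol F6 (14α-OH). Mono-butanoylation of the less hindered acyclic C2 hydroxyl (1 equiv butanoic anhydride, DMAP, −40 °C), in preference to the axial C14 hydroxyl that is syn-axial to the C12 ether, returns the route at 27.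

**Further compounds**

F1 | step 12 | methyl 5-{[tert-butyl(diphenyl)silyl]oxy}-2-oxopentanoate | COC(=O)C(=O)CCCO[Si](c1ccccc1)(c1ccccc1)C(C)(C)C
F2 | step 12 | methyl (2Z)-2-acetoxy-5-{[tert-butyl(diphenyl)silyl]oxy}pent-2-enoate | COC(=O)/C(OC(C)=O)=C/CCO[Si](c1ccccc1)(c1ccccc1)C(C)(C)C
F3 | step 12 | ester analogue of cycloadduct 20 (CO2Me in place of CHO on C11) | CC(C)(C)[Si]1(C(C)(C)C)O[C@@H](CC/C(C)=C\CO[Si](c2ccccc2)(c2ccccc2)C(C)(C)C)[C@]2(C)[C@@H](CCO[Si](c3ccccc3)(c3ccccc3)C(C)(C)C)[C@@](C(=O)OC)(OC(C)=O)[C@H](OCc3ccc(OC)cc3)C=C2O1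
F4 | step 26 | C7 epimer of the target | CCCC(=O)O[C@H]1CC/C(C)=C\[C@@H]2OC(=O)C(C)=C2C[C@H]2[C@@]3(C)O[C@H]3C[C@H](OC(C)=O)[C@]12C
F5 | step 26 | 2-(triisopropylsilyloxy)furan derived from F4 | CCCC(=O)O[C@H]1CC/C(C)=C\c2oc(O[Si](C(C)C)(C(C)C)C(C)C)c(C)c2C[C@H]2[C@@]3(C)O[C@H]3C[C@H](OC(C)=O)[C@]12C
F6 | step 17 | 1,3-anti diol (2-OH, 14α-OH; 11β-OH, 12α-OPMB) | O[C@@H](CC/C(C)=C\CO[Si](c1ccccc1)(c1ccccc1)C(C)(C)C)[C@]1(C)[C@@H](CCO[Si](c2ccccc2)(c2ccccc2)C(C)(C)C)[C@@](C)(O)[C@H](OCc2ccc(OC)cc2)C[C@@H]1O
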